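**Retrosynthetic overview**

- The last bond made is the O–CH3 bond at C5: the target is the methyl ether of the 5-hydroxy-6,7-dimethoxyflavone.
- The strategy rests on ring A of the chromenone (C5, C6, C7, C8, C8a, C4a): oxygen at C5, vicinal methoxy groups at C6 and C7, hydrogen at C8, fusion to ring C at C4a=C8a. Ring A is cut at C4a–C5, which leads back to a 2,3-dimethoxycyclobutenone carrying the 6-aryl-4-pyranon-2-yl group at C4 (thermal 4π opening, then 6π closure).
- The C8–C8a bond comes from a palladium-catalysed coupling of the 2-aryl-4-pyranone, zincated at its oxygen-flanked carbon, with 4-chloro-2,3-dimethoxycyclobutenone (from dimethyl squarate by reduction and chlorination).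
- The pyranone (ring C with ring B attached) comes from 1,2,3,4-tetramethoxybenzene by Friedel–Crafts acetylation, Claisen condensation, dianion formylation and cyclodehydration.
- Order of rings: ring B is purchased, ring C is built, the four-membered ring is attached, ring A is formed last.

Key step: step 7

Remark on the chemistry: flavone numbering is used for the chromenone. The target has no stereocentre, so the cyclobutenone intermediates are handled as racemates.

**Route**

Step 1
Reactants: 1 1,2,3,4-tetramethoxybenzene; 2 acetyl chloride
Product: 3 1-(2,3,4,5-tetramethoxyphenyl)ethan-1-one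
Conditions: AcCl (1.1 equiv), SnCl4 (1.1 equiv), CH2Cl2, −10 to 0 °C; ice/aq HCl
Reagents that add atoms: none
Why: Friedel–Crafts acylation, in which the two free ring positions of 1 are equivalent so that a single ketone should form, and the mild Lewis acid SnCl4 at low temperature should spare the methoxy group ortho to the new carbonyl from chelation-driven demethylation.

Step 2
Reactants: 3 1-(2,3,4,5-tetramethoxyphenyl)ethan-1-one; 4 ethyl acetate
Product: 5 1-(2,3,4,5-tetramethoxyphenyl)butane-1,3-dione
Conditions: NaH (3 equiv), EtOAc (5 equiv), THF, 65 °C; aq HCl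
Reagents that add atoms: none
Why: Crossed Claisen condensation, in which the sodium enolate of the aryl methyl ketone is acylated by ethyl acetate and the equilibrium is drawn forward by deprotonation of the β-diketone formed.

Step 3
Reactants: 5 1-(2,3,4,5-tetramethoxyphenyl)butane-1,3-dione; 6 ethyl formate
Product: 8 2-(2,3,4,5-tetramethoxyphenyl)-4H-pyran-4-one, via diketo aldehyde 7 (not isolated)
Conditions: LiN(iPr)2 (3.2 equiv), THF, −78 to 0 °C; HCO2Et, −78 °C to rt; aq HCl; then TsOH·H2O (cat.), toluene, 80 °C
Reagents that add atoms: none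
Why: Terminal acylation of a β-diketone dianion (a second Claisen condensation) should place the formyl group on the methyl-derived carbanion, and acid-catalysed cyclodehydration of the 1,3,5-tricarbonyl compound should close ring C by attack of the aryl ketone enol oxygen on the formyl carbon.

Step 4
Reactants: 9 dimethyl squarate
Product: 10 4-hydroxy-2,3-dimethoxycyclobut-2-en-1-one (racemic)
Conditions: LiAlH(OtBu)3 (1.05 equiv), THF, −78 °C; cold water, pH 7 work-up
Reagents that add atoms: none
Why: Chemoselective 1,2-reduction of one of the two equivalent carbonyl groups by a bulky alkoxyaluminium hydride should stop at the alkoxide, which resists a second hydride at low temperature, and the new carbinol centre is formed as a racemate of no consequence.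

Step 5
Reactants: 10 4-hydroxy-2,3-dimethoxycyclobut-2-en-1-one (racemic)
Product: 11 4-chloro-2,3-dimethoxycyclobut-2-en-1-one (racemic)
Conditions: SOCl2 (1.1 equiv), 2,6-lutidine (1.2 equiv), Et2O, −20 to 0 °C; filter, concentrate cold, use at once
Reagents that add atoms: thionyl chloride, O=S(Cl)Cl
Why: Deoxychlorination through a chlorosulfite should be fast at low temperature because the allylic C4 cation is stabilised by the 2-methoxy group, the conjugated 4-chloro isomer is the expected thermodynamic product, and either allylic isomer would give the same η3 palladium complex in step 6.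

Step 6
Reactants: 8 2-(2,3,4,5-tetramethoxyphenyl)-4H-pyran-4-one; 11 4-chloro-2,3-dimethoxycyclobut-2-en-1-one (racemic)
Product: 13 2,3-dimethoxy-4-[4-oxo-6-(2,3,4,5-tetramethoxyphenyl)-4H-pyran-2-yl]cyclobut-2-en-1-one (racemic), via pyranonylzinc chloride 12 (not isolated)
Conditions: Zn(TMP)Cl·LiCl (1.1 equiv; TMP = 2,2,6,6-tetramethylpiperidide), THF, 25 °C; then 11 (1.2 equiv), Pd(dba)2 (3 mol %), P(2-furyl)3 (6 mol %), 0 to 20 °C; work-up and chromatography below 20 °C
Reagents that add atoms: none
Why: Directed zincation by the hindered zinc amide should remove the most acidic ring proton, the oxygen-flanked C6–H, as in the C2 zincation of chromones, and Negishi cross-coupling of 12 with the η3-oxocyclobutenyl palladium chloride formed from 11 and zerovalent palladium should give, by reductive elimination at the unsubstituted allyl terminus, the conjugated cyclobutenone as in the Stille couplings of 4-chlorocyclobutenones, the new C4 centre being racemic and lost in step 7.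

Step 7
Reactants: 13 2,3-dimethoxy-4-[4-oxo-6-(2,3,4,5-tetramethoxyphenyl)-4H-pyran-2-yl]cyclobut-2-en-1-one (racemic)
Product: 16 5-hydroxy-6,7-dimethoxy-2-(2,3,4,5-tetramethoxyphenyl)-4H-chromen-4-one, via dienylketene 14 (not isolated), via cyclohexadienone 15 (not isolated)
Conditions: degassed toluene (0.01 M), 110 °C, argon
Reagents that add atoms: none
Why: Heating cleaves the C1–C4 bond of the cyclobutenone in a reversible conrotatory 4π ring opening to dienylketene 14, whose ketene carbon then bonds to pyranone C3 (flavone C4a) in a thermally allowed disrotatory 6π electrocyclization, and cyclohexadienone 15, whose C4a–H lies between two carbonyl groups, should enolise at once to the hydrogen-bonded 5-hydroxy arene. The closest known reaction type is the thermal rearrangement of 4-aryl, 4-alkenyl and 4-heteroaryl cyclobutenones to phenols and fused phenols, the aromatisation stage of cyclobutenone-based benzannulations; only the pyranonyl substituent is new. Ring A is closed as a six-membered carbocycle by this 6π electrocyclization, which forms the C4a–C5 bond, the squarate carbons becoming C5 (oxygen-bearing), C6 and C7 (methoxy-bearing) and C8 (CH). No stereocentre is created in 16, and the C4 centre of 13 and the transient C4a centre of 15 are lost on ring opening and enolisation. Two selectivities are needed: the site of closure is fixed because the pyranone carbon that carries the side chain has only one carbon neighbour, the other being the ring oxygen, and the inward rotation that places the pyranone cis to the ketene need not be preferred because the outward-rotated ketene recloses to 13 while the productive isomer is drained irreversibly by aromatisation.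

Step 8
Reactants: 16 5-hydroxy-6,7-dimethoxy-2-(2,3,4,5-tetramethoxyphenyl)-4H-chromen-4-one
Product: 17 Agehoustin B, 5,6,7-trimethoxy-2-(2,3,4,5-tetramethoxyphenyl)-4H-chromen-4-one
Conditions: Me2SO4 (3 equiv), K2CO3 (5 equiv), acetone, reflux
Reagents that add atoms: dimethyl sulfate, COS(=O)(=O)OC
Why: Williamson-type O-methylation, in which the hydrogen-bonded 5-hydroxyl group is the only acidic site and should be alkylated by dimethyl sulfate under prolonged heating with excess carbonate.

**Compound list**

1 | 1,2,3,4-tetramethoxybenzene | COc1ccc(OC)c(OC)c1OC | starting material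
2 | acetyl chloride | CC(=O)Cl | starting material
3 | 1-(2,3,4,5-tetramethoxyphenyl)ethan-1-one | CC(=O)c1cc(OC)c(OC)c(OC)c1OC | intermediate
4 | ethyl acetate | CCOC(C)=O | starting material
5 | 1-(2,3,4,5-tetramethoxyphenyl)butane-1,3-dione | CC(=O)CC(=O)c1cc(OC)c(OC)c(OC)c1OC | intermediate
6 | ethyl formate | CCOC=O | starting material
7 | 3,5-dioxo-5-(2,3,4,5-tetramethoxyphenyl)pentanal (present as its enols) | O=CCC(=O)CC(=O)c1cc(OC)c(OC)c(OC)c1OC | intermediate (not isolated)
8 | 2-(2,3,4,5-tetramethoxyphenyl)-4H-pyran-4-one | COc1cc(-c2cc(=O)cco2)c(OC)c(OC)c1OC | intermediate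
9 | dimethyl squarate (3,4-dimethoxycyclobut-3-ene-1,2-dione) | COC1=C(OC)C(=O)C1=O | starting material
10 | 4-hydroxy-2,3-dimethoxycyclobut-2-en-1-one (racemic) | COC1=C(OC)C(O)C1=O | intermediate
11 | 4-chloro-2,3-dimethoxycyclobut-2-en-1-one (racemic) | COC1=C(OC)C(Cl)C1=O | intermediate
12 | [4-oxo-6-(2,3,4,5-tetramethoxyphenyl)-4H-pyran-2-yl]zinc chloride (LiCl complex) | COc1cc(-c2cc(=O)cc([Zn]Cl)o2)c(OC)c(OC)c1OC | intermediate (not isolated)
13 | 2,3-dimethoxy-4-[4-oxo-6-(2,3,4,5-tetramethoxyphenyl)-4H-pyran-2-yl]cyclobut-2-en-1-one (racemic) | COC1=C(OC)C(c2cc(=O)cc(-c3cc(OC)c(OC)c(OC)c3OC)o2)C1=O | intermediate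
14 | (3E)-2,3-dimethoxy-4-[4-oxo-6-(2,3,4,5-tetramethoxyphenyl)-4H-pyran-2-yl]buta-1,3-dien-1-one (ketene carbon cis to the pyranone ring) | O=C=C(OC)/C(OC)=C\c1cc(=O)cc(-c2cc(OC)c(OC)c(OC)c2OC)o1 | intermediate (not isolated)
15 | 6,7-dimethoxy-2-(2,3,4,5-tetramethoxyphenyl)-4aH-chromene-4,5-dione (racemic) | O=C1C(OC)=C(OC)C=C2OC(-c3cc(OC)c(OC)c(OC)c3OC)=CC(=O)C12 | intermediate (not isolated)
16 | 5-hydroxy-6,7-dimethoxy-2-(2,3,4,5-tetramethoxyphenyl)-4H-chromen-4-one | COc1cc(-c2cc(=O)c3c(O)c(OC)c(OC)cc3o2)c(OC)c(OC)c1OC | intermediate
17 | Agehoustin B, 5,6,7-trimethoxy-2-(2,3,4,5-tetramethoxyphenyl)-4H-chromen-4-one | COc1cc(-c2cc(=O)c3c(OC)c(OC)c(OC)cc3o2)c(OC)c(OC)c1OC | target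

**Step count**

Total steps: 8. Longest linear sequence: 6 steps (steps 1, 2, 3, 6, 7, 8); the squarate branch (steps 4 and 5) joins at step 6.

**Steps most likely to fail**

Step 6. Coordination of the amide base to the C4 carbonyl may divert deprotonation to a carbonyl-flanked position (C3–H or C5–H) in competition with the oxygen-flanked C6–H. The zinc and lithium chlorides may also ionise 11, so that bond formation bypasses palladium and reaches the methoxy-bearing allyl terminus. The fallback sets out from 8 and 11 and comes back at 13. The zinc species from 8 would be quenched with iodine and the iodides separated to give 2-iodo-6-(2,3,4,5-tetramethoxyphenyl)-4H-pyran-4-one F1, so that the constitution can be secured before the sensitive chloride is committed. Stannylation of F1 with (Bu3Sn)2 and Pd(PPh3)4 in toluene at 80 °C would give 2-(tributylstannyl)-6-(2,3,4,5-tetramethoxyphenyl)-4H-pyran-4-one F2. A salt-free Stille coupling of F2 with 11 (PdCl2(PhCN)2, P(2-furyl)3, CuI, DMF, 25 °C), the established way of substituting 4-chlorocyclobutenones, would then deliver 13.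

Step 7. Ring opening may keep the pyranone rotated outward for most of the time. The small stationary amount of inward ketene may then be consumed by dimerisation, by traces of water or by the acidic C4–H of unreacted 13 before it closes onto the weakly aromatic pyranone. The fallback sets out from 3 and comes back at 17 by a Baker–Venkataraman assembly that does not build ring A. Ketone 3 would be degraded by the Ortoleva–King sequence (I2, pyridine, 100 °C; then aq NaOH) to 2,3,4,5-tetramethoxybenzoic acid F3, and SOCl2 would convert this into 2,3,4,5-tetramethoxybenzoyl chloride F4. Acylation of purchased 1-(6-hydroxy-2,3,4-trimethoxyphenyl)ethan-1-one F5 with F4 in pyridine would give 2-acetyl-3,4,5-trimethoxyphenyl 2,3,4,5-tetramethoxybenzoate F6. Baker–Venkataraman rearrangement (KOH, pyridine, 50 °C) would give 1-(6-hydroxy-2,3,4-trimethoxyphenyl)-3-(2,3,4,5-tetramethoxyphenyl)propane-1,3-dione F7, and cyclodehydration (cat. H2SO4, AcOH, 100 °C) would give 17 directly.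

Step 5. Ionisation of the activated C4 oxygen may be followed by loss of methanol to the cyclobutenedione, or the chloride may hydrolyse during isolation. The fallback sets out from 10 and comes back at 13. Alcohol 10 would be acylated with methyl chloroformate and pyridine in CH2Cl2 at −20 °C to the storable methyl 2,3-dimethoxy-4-oxocyclobut-2-en-1-yl carbonate F8 (racemic). F8 would be ionised by zerovalent palladium (Pd(dba)2, P(2-furyl)3, THF, 0 to 20 °C) in the presence of zinc reagent 12, an allylic-carbonate cross-coupling with an organozinc, to give 13 without a free chloride.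

**Further compounds**

F1 | step 6 | 2-iodo-6-(2,3,4,5-tetramethoxyphenyl)-4H-pyran-4-one | COc1cc(-c2cc(=O)cc(I)o2)c(OC)c(OC)c1OC
F2 | step 6 | 2-(tributylstannyl)-6-(2,3,4,5-tetramethoxyphenyl)-4H-pyran-4-one | CCCC[Sn](CCCC)(CCCC)c1cc(=O)cc(-c2cc(OC)c(OC)c(OC)c2OC)o1
F3 | step 7 | 2,3,4,5-tetramethoxybenzoic acid | COc1cc(C(=O)O)c(OC)c(OC)c1OC
F4 | step 7 | 2,3,4,5-tetramethoxybenzoyl chloride | COc1cc(C(=O)Cl)c(OC)c(OC)c1OC
F5 | step 7 | 1-(6-hydroxy-2,3,4-trimethoxyphenyl)ethan-1-one | CC(=O)c1c(O)cc(OC)c(OC)c1OC
F6 | step 7 | 2-acetyl-3,4,5-trimethoxyphenyl 2,3,4,5-tetramethoxybenzoate | CC(=O)c1c(OC(=O)c2cc(OC)c(OC)c(OC)c2OC)cc(OC)c(OC)c1OC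
F7 | step 7 | 1-(6-hydroxy-2,3,4-trimethoxyphenyl)-3-(2,3,4,5-tetramethoxyphenyl)propane-1,3-dione | COc1cc(C(=O)CC(=O)c2c(O)cc(OC)c(OC)c2OC)c(OC)c(OC)c1OC
F8 | step 5 | methyl 2,3-dimethoxy-4-oxocyclobut-2-en-1-yl carbonate (racemic) | COC(=O)OC1C(OC)=C(OC)C1=O
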